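The readings come from a simulation with constants of no real substance; the scatter is artificial.

The easy step is the size of the catalyst charge: in the noon run it is 0.200% of the substrate charged, so one pass of the whole catalyst turns that fraction of the charge into product.

| flask | substrate | reagent | free catalyst | temperature | remark | time |
|---|---|---|---|---|---|---|
| spring | 0.084 M | 2.5 M | 1 mM | 5 °C | run made earlier |  |
| midnight | 0.38 M | 2.5 M | 1 mM | 27 °C | run made earlier |  |
| noon | 0.50 M | 1.2 M | 1 mM | 5 °C | run made earlier |  |
| larch | 0.50 M | 2.50 M | 1.0 mM | 35 °C |  | 15 min |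
| alder | 0.15 M | 2.50 M | 1.0 mM | −5 °C |  | 15 min |
| ash | 0.50 M | 2.50 M | 1.0 mM | −5 °C |  | 15 min |
| cedar | 0.30 M | 0.800 M | 1.0 mM | 35 °C |  | 15 min |
| birch | 0.50 M | 0.600 M | 1.0 mM | 35 °C |  | 15 min |

- spring (time / min: product / %, substrate / %): 4.00: 7.8, 93.6; 12.0: 21.1, 79.6; 20.0: 32.3, 67.8; 40.0: 56.2, 43.6; 50.0: 65.4, 34.6; 60.0: 72.8, 27.1
- midnight (time / min: product / %, substrate / %): 2.50: 13.3, 87.0; 5.00: 25.3, 73.8; 8.00: 37.6, 61.2; 10.0: 47.3, 52.5; 12.0: 53.8, 45.0; 15.0: 63.8, 36.8
- noon (time / min: product / %, substrate / %): 6.00: 3.7, 96.6; 12.0: 5.2, 93.8; 20.0: 10.6, 89.4; 40.0: 20.3, 79.4; 60.0: 29.9, 70.0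

(each reading ± 0.5 percentage points)

* the flasks by amount of product, in percent of the substrate charged, highest first, at 15 min (larch / alder / ash / cedar / birch)
* the amount of product, in percent of the substrate charged of the flask you put first, at 15 min
* the amount of product, in percent of the substrate charged of the flask you put last, at 15 min

So a straight product line can be read as a count of passes, and noon's line climbs in nearly equal steps, 10.6%, 20.3%, 29.9%. The cycle time, the minutes one catalyst needs per product, is the catalyst's fraction of the charge times the time, over the fraction turned: for noon 0.401 min. The first midnight reading, taken while substrate stands near its charge, gives 0.0495 min at 27 °C. But midnight also differs from noon in reagent and substrate, so the factor 8.11 mixes these with temperature, and what follows is rough.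

Spread evenly over the degrees, that factor carries noon down to ash at −5 °C as a cycle time of 1.04 min, so my reckoning for ash at 15 min is 2.89%. Reckoned the same way at alder's own −5 °C, the cycle time is 1.04 min, and alder reaches 9.62%, since its catalyst fraction is larger, so ash stands below alder. Carried up to 35 °C, the same factor passes larch's whole charge in 11.6 min, inside 15 min, so larch's line has to bend as its substrate falls.

The forecast gives larch > cedar > birch > alder > ash, with 80% first and 5% last, and adds: “The extrapolation is uncertain”.

The flasks give larch > cedar > birch > alder > ash, from 83.0% down to 3.43%.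

    reagent + free catalyst → catalyst intermediate A (k = 45.0 M⁻¹ min⁻¹, Ea = 49.0 kJ mol⁻¹)
    substrate + catalyst intermediate A ⇌ catalyst intermediate B (K = 17.0 M⁻¹, k = 220 M⁻¹ min⁻¹, Ea = 48.0 kJ mol⁻¹, ΔH = −52.0 kJ mol⁻¹)
    catalyst intermediate B → free catalyst + product (k = 180 min⁻¹, Ea = 79.0 kJ mol⁻¹)
    (constants at 35 °C)

Ash's 3.43% means a cycle time of 0.875 min, against 1.04 min reckoned and 0.401 min in noon. In ash at 7.24 min, catalyst intermediate B has a half-life of 0.38 min on its way to free catalyst and product, longer than the 0.11 min of free catalyst at that moment and the 0.11 min of catalyst intermediate A by its forward step alone at 15.0 min, when this resting state holds 63.9% of the catalyst. Ash's cycle time carried to 40 min gives 9.15%, and ash left until then holds 9.17%.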